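Look at the leftover first: in the north-west run about a third of the charge is still unreacted at 6.00 d, yet Rgt.Sbt reads 53%, which is 3 percentage points more than the half of the charge that was Sbt, against a scatter of 1.5 points.

all flasks: Sbt 0.10 M; Sbt2 0.10 M

|  | Rgt | Cat | Tsp | remark | time |
|---|---|---|---|---|---|
| north-west | 0.20 M | 1 mM | 0.15 mM | run made earlier |  |
| north | 0.20 M | 1 mM | 0.33 mM | run made earlier |  |
| flask | 0.200 M | 1.0 mM | 0.22 mM |  | 10 d |

- north-west (time / d: Rgt.Sbt / %, Rgt.Sbt2 / %): 0.500: 28, 4; 1.67: 44, 10; 3.00: 48, 13; 4.00: 52, 13; 6.00: 53, 13
- north (time / d: Rgt.Sbt / %, Rgt.Sbt2 / %): 0.500: 27, 8; 0.833: 33, 10; 1.67: 45, 12; 3.00: 50, 14; 6.00: 52, 13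

(readings scatter by 1.5 percentage points)

- Rgt.Sbt and Rgt.Sbt2 together, in percent of the Sbt and Sbt2 charged together, at 10 d
- excess of Rgt.Sbt over Rgt.Sbt2 in the product at 10 d
- whether the exchange between Sbt and Sbt2 keeps pace with the reaction: how far the product's excess at 10 d gets from its value without exchange to its value with instant exchange (above 80% keeps pace, below 20% hardly takes part, else lags behind)

- Rgt is single-handed; Sbt and Sbt2 are mirror images of each other, charged as a racemate, each of them at the stated concentration
- the earlier runs were read with a standard deviation of 1.5 percentage points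
- an excess is the difference of the two amounts in percent of their sum
- an excess is below zero if the other one leads
- the handed part of Rgt does not stay in what it makes, so the products of the two hands are mirror images too

So some Sbt2 seems to have become Sbt on the way, and the question is how quickly. Pool the last readings of both runs: Rgt.Sbt over Rgt.Sbt2 comes to 4.04. Call this the split: the Rgt.Sbt made per unit of Rgt.Sbt2, which is the selectivity factor while Sbt and Sbt2 stand level.

Without exchange, Rgt.Sbt stops at that half, so at the north-west total of 66.0% the split is at most 3.12, but the pooled split is larger. The first readings of both runs, pooled, give 4.58, and with two small Rgt.Sbt2 readings behind it, that is the same split within the scatter.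

In these two runs the split holds within the scatter from the first readings to the last, and I read that as an exchange that keeps pace. The excess is then the split less one over the split plus one, 60.3%, and this is my reckoning for the flask, whose Tsp lies between the two runs.

The forecast gives 66% together and an excess of 60%, and it says the exchange lags behind, with the words “Early conversions suggest a selectivity of about 8–10” among its grounds.

The flask gives 70.5% together, an excess of 59.8%, and an exchange that keeps pace, 99% of the way.

    Rgt + Sbt → Rgt.Sbt (k = 0.00644 M⁻¹ min⁻¹)
    Rgt + Sbt2 → Rgt.Sbt2 (k = 0.00161 M⁻¹ min⁻¹)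
    Sbt + Cat ⇌ Sbt2 + Cat, rate k3*[Cat]*[Sbt] forward; the back reaction follows from the equilibrium constant (k = 37.8 M⁻¹ min⁻¹)
    Cat + Tsp → Cat.Tsp (k = 182 M⁻¹ min⁻¹)
    Cat → Zed (k = 3.19 × 10⁻⁷ min⁻¹)
    Rgt ⇌ Imd (K = 6.52, k = 3.03 × 10⁻⁴ min⁻¹)

The leftover in the flask stands nearly level: the excess of Sbt2 over Sbt among what is left is 0.0264% at 5.00 d. Dividing the flask's total by the split plus one gives 14.0% of the charge as Rgt.Sbt2, and the flask holds 14.2%. In the neighbour with 0.080 M of Rgt the total is 31.5%, so the same division gives 6.25%, and that neighbour holds 6.31%.

The numbers in the tables stem from a simulated flask with constants of no real substance; the scatter is artificial.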